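**Strategy.** Everything rests on disconnecting rings A and B together across the A/B fusion bond C5–C10 and the C3–C4 bond. A single intramolecular Diels–Alder reaction of a 1,3,8-nonatriene, a 1,4-bis(silyloxy)diene (C10=C1–C2=C3) on C9 adding to a (Z)-2-methylenoate (C4=C5) on C6, closes cyclohexene ring A and cyclopentane ring B and sets the contiguous stereocentres C3, C4, C5 and C10 (C4 and C10 quaternary) that surround that fusion bond. The precursor is an enantiopure C/D bicyclo[3.2.1]octane (16-methylene, 12,13-acetonide) carrying the dienyl group on C9 and, on C8, the C6 side chain with the enoate and a TIPS-protected C7 hydroxymethyl group.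

Key step: step 19

Remark: all intermediates carry gibberellane numbers (C1–C19); salts of numbered compounds (enolates, alkoxides, phosphonate anions) get no number of their own; C7 is protected as a TIPS ether so that one fluoride treatment after the key step frees O3, O7 and O10 together.

**Route**

Step 1
Reactants: 1 3-[(tert-butyldimethylsilyl)oxy]propanal; 2 methyl vinyl ketone
Product: 3 (S)-2-{[(tert-butyldimethylsilyl)oxy]methyl}-5-oxohexanal
Conditions: (S)-α,α-diphenylprolinol methyl ether (5 mol%), ethyl 3,4-dihydroxybenzoate (20 mol%), neat, 4 °C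
Reagents that add atoms: none
Why: Enamine-catalysed Michael addition of the aldehyde to the enone, in which the diphenyl(methoxy)methyl group shields one face of the E-enamine so that C9 should form in the (S) sense shown (the enantiomeric catalyst is used if the sense proves opposite), the catechol co-catalyst keeping the medium mild enough to avoid loss of the β-silyloxy group.

Step 2
Reactants: 3 (S)-2-{[(tert-butyldimethylsilyl)oxy]methyl}-5-oxohexanal
Product: 5 (R)-4-{[(tert-butyldimethylsilyl)oxy]methyl}cyclohex-2-en-1-one, via aldol adduct 4 (not isolated)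
Conditions: Bn2NH2+ CF3CO2− (20 mol%), PhMe, 50 °C
Reagents that add atoms: none
Why: Amine-salt-catalysed intramolecular aldol condensation (Robinson-type ring closure) of the methyl ketone onto the aldehyde followed by dehydration, which leaves the C9 centre untouched (it becomes the (R)-configured γ-carbon of the enone).

Step 3
Reactants: 5 (R)-4-{[(tert-butyldimethylsilyl)oxy]methyl}cyclohex-2-en-1-one; 6 1-(tert-butyldimethylsilyloxy)-1-methoxyethene
Product: 7 methyl 2-[(1S,6R)-3-[(tert-butyldimethylsilyl)oxy]-6-{[(tert-butyldimethylsilyl)oxy]methyl}cyclohex-2-en-1-yl]acetate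
Conditions: TBSOTf (5 mol%), CH2Cl2, −78 °C
Reagents that add atoms: none
Why: Mukaiyama–Michael addition of the ketene silyl acetal with silyl transfer to oxygen, which gives the C13–C14 silyl enol ether regiospecifically; the new C8–H centre (addition anti to the C9 substituent) is removed again in step 4.

Step 4
Reactants: 7 methyl 2-[(1S,6R)-3-[(tert-butyldimethylsilyl)oxy]-6-{[(tert-butyldimethylsilyl)oxy]methyl}cyclohex-2-en-1-yl]acetate
Product: 8 methyl 2-[(6R)-6-{[(tert-butyldimethylsilyl)oxy]methyl}-3-oxocyclohex-1-en-1-yl]acetate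
Conditions: Pd(OAc)2 (1.05 equiv), MeCN, rt
Reagents that add atoms: none
Why: Saegusa–Ito oxidation, in which palladation of the silyl enol ether and β-hydride elimination regenerate the C14=C8 enone, now carrying the acetate arm (C6–C5) on C8, with C9 as the only stereocentre.

Step 5
Reactants: 8 methyl 2-[(6R)-6-{[(tert-butyldimethylsilyl)oxy]methyl}-3-oxocyclohex-1-en-1-yl]acetate; 9 (2-bromoallyl)trimethylsilane
Product: 10 methyl 2-[(1R,2R)-1-(2-bromoprop-2-en-1-yl)-2-{[(tert-butyldimethylsilyl)oxy]methyl}-5-oxocyclohexyl]acetate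
Conditions: TiCl4 (1.1 equiv), CH2Cl2, −78 °C
Reagents that add atoms: none
Why: Hosomi–Sakurai conjugate allylation of the TiCl4-activated β,β-disubstituted enone, in which the allylsilane attacks C8 anti to the pseudoaxial C9 substituent, so that quaternary C8 forms with the bromoallyl group (C15) trans and the acetate arm (C6) cis to C10.

Step 6
Reactants: 10 methyl 2-[(1R,2R)-1-(2-bromoprop-2-en-1-yl)-2-{[(tert-butyldimethylsilyl)oxy]methyl}-5-oxocyclohexyl]acetate
Product: 12 cis-fused keto δ-lactone (4a-(2-bromoallyl)hexahydro-1H-isochromene-3,6-dione; lactone C5(=O)–O–C10; ketone C13), via hydroxy ester 11 (not isolated)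
Conditions: 1 M HCl, THF, rt; then p-TsOH (cat.), PhMe, 60 °C
Reagents that add atoms: none
Why: Acidic cleavage of the primary silyl ether followed by acid-catalysed transesterification, which closes the δ-lactone because the C10 hydroxyl and the C6 acetate arm are cis on ring C; no stereocentre is affected.

Step 7
Reactants: 12 cis-fused keto δ-lactone
Product: 13 12-hydroxy keto lactone (OH on C12 anti to the C10 arm)
Conditions: NaHMDS (1.1 equiv), THF, −78 °C; then 2-(phenylsulfonyl)-3-phenyloxaziridine, −78 °C; aq. NH4Cl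
Reagents that add atoms: (±)-trans-2-(phenylsulfonyl)-3-phenyloxaziridine O=S(=O)(c1ccccc1)N1OC1c1ccccc1
Why: Kinetic enolisation of the ketone toward the less hindered C12 (C14 is neopentyl and the lactone is the weaker acid) and electrophilic enolate hydroxylation (Davis oxidation), the oxidant being expected to enter anti to the C10 arm to give mainly the 12-epimer shown, whose configuration is reset in steps 9 and 10.

Step 8
Reactants: 13 12-hydroxy keto lactone
Product: 15 tricyclic 12β,13-diol lactone (C/D bicyclo[3.2.1]octane with 16-methylene and bridgehead 13-OH; δ-lactone fused at C8–C9), via alkenylchromium 14 (not isolated)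
Conditions: CrCl2 (6 equiv), NiCl2 (5 mol%), DMSO, rt to 50 °C
Reagents that add atoms: none
Why: Nozaki–Hiyama–Kishi reaction, in which nickel inserts into the vinyl bromide, transmetalation gives the alkenylchromium(III) species and this adds to the C13 ketone in a 5-exo closure; the axial bromoallyl group can reach only one face of the carbonyl, so C13 forms as the bridgehead carbinol of the bicyclo[3.2.1]octane.

Step 9
Reactants: 15 tricyclic 12β,13-diol lactone
Product: 16 13-hydroxy-12-oxo lactone (α-ketol)
Conditions: (COCl)2, DMSO, CH2Cl2, −78 °C; Et3N, −78 to −20 °C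
Reagents that add atoms: none
Why: Swern oxidation of the only secondary hydroxyl (the bridgehead tertiary 13-OH cannot be oxidised), run cold and worked up quickly to avoid α-ketol rearrangement, erases the wrongly configured C12.

Step 10
Reactants: 16 13-hydroxy-12-oxo lactone
Product: 17 12α,13-diol lactone (cis-diol)
Conditions: L-Selectride (2.5 equiv), THF, −78 °C; aq. NH4Cl
Reagents that add atoms: none
Why: Steric-approach-controlled ketone reduction, in which the axial C10 methylene on C9 is 1,3-syn to the α face of C12, so the bulky hydride should attack from the side of the C15–C16 bridge and give the axial 12α-alcohol cis to O13.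

Step 11
Reactants: 17 12α,13-diol lactone
Product: 18 12α,13-O-isopropylidene lactone
Conditions: Me2C(OMe)2, PPTS (cat.), CH2Cl2, rt
Reagents that add atoms: 2,2-dimethoxypropane COC(C)(C)OC
Why: Acid-catalysed transketalisation, in which the cis (axial–equatorial) 12α,13-diol forms the dioxolane readily under conditions mild enough for the tertiary allylic alcohol.

Step 12
Reactants: 18 12α,13-O-isopropylidene lactone; 19 (triisopropylsiloxy)methyl chloride
Product: 20 6β-[(triisopropylsilyloxy)methyl] lactone (C7 cis to C15 and H9)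
Conditions: LDA (1.2 equiv), THF, −78 °C; then 19, −78 to −40 °C
Reagents that add atoms: none
Why: Alkylation of the lactone lithium enolate with an α-chloro ether, in which C14 stands axial on the lactone ring next to C6 and ring C covers that face, so the electrophile should enter from the face of H9 and place C7 cis to C15 (the 6β configuration of the target).

Step 13
Reactants: 20 6β-[(triisopropylsilyloxy)methyl] lactone
Product: 21 lactol (C5 hemiacetal; anomer mixture)
Conditions: DIBAL-H (1.2 equiv), CH2Cl2, −78 °C; Rochelle salt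
Reagents that add atoms: none
Why: Partial reduction of the lactone with DIBAL-H at low temperature stops at the tetrahedral aluminium hemiacetal, which gives the lactol on work-up without touching C6.

Step 14
Reactants: 21 lactol; 22 methyl 2-[bis(2,2,2-trifluoroethoxy)phosphoryl]propanoate
Product: 24 (Z)-enoate alcohol (C9–CH2OH; C6 chain CH(CH2OTIPS)–CH=C(CH3)CO2Me), via hydroxy aldehyde 23 (not isolated)
Conditions: 22, KHMDS, 18-crown-6, THF, −78 °C; then 21; AcOH quench at −78 °C
Reagents that add atoms: none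
Why: Still–Gennari variant of the Horner–Wadsworth–Emmons reaction on the open hydroxy-aldehyde form of the lactol, where the electron-poor trifluoroethyl phosphonate makes elimination of the syn adduct fast and should give the (Z)-2-methylenoate, the cold acidic quench guarding against epimerisation at C6 and re-addition of the C10 alkoxide.

Step 15
Reactants: 24 (Z)-enoate alcohol
Product: 25 (Z)-enoate C10 aldehyde
Conditions: Dess–Martin periodinane, CH2Cl2, 0 °C to rt
Reagents that add atoms: none
Why: Dess–Martin oxidation of the only free (primary) alcohol to the aldehyde under near-neutral conditions that should not epimerise C9 or C6.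

Step 16
Reactants: 25 (Z)-enoate C10 aldehyde; 26 tert-butyldimethyl(prop-2-yn-1-yloxy)silane
Product: 29 allylic alcohol (C10 carbinol; epimer mixture; (E)-C1=C2; C3–OTBS), via alkenylzirconocene 27 (not isolated), via alkenylzinc 28 (not isolated)
Conditions: 26, Cp2Zr(H)Cl, CH2Cl2, rt; Me2Zn, −65 °C; then 25, 0 °C
Reagents that add atoms: none
Why: Hydrozirconation of the terminal alkyne (syn addition, zirconium on the terminal carbon), Zr-to-Zn transmetalation and 1,2-addition of the (E)-alkenylzinc to the aldehyde, a reagent that leaves the enoate ester untouched; the new carbinol centre is removed in step 17.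

Step 17
Reactants: 29 allylic alcohol
Product: 30 (E)-enone (C10 ketone; C3–OTBS)
Conditions: Dess–Martin periodinane, CH2Cl2, rt
Reagents that add atoms: none
Why: Dess–Martin oxidation of the secondary allylic alcohol to the (E)-enone without base, so that C9 next to the new ketone keeps its configuration.

Step 18
Reactants: 30 (E)-enone
Product: 31 Diels–Alder precursor: C/D bicycle with the (1Z,3E)-1,4-bis(tert-butyldimethylsilyloxy)buta-1,3-dienyl group on C9 and the (Z)-enoate on C6 (C7–OTIPS)
Conditions: TBSOTf (1.3 equiv), Et3N (3 equiv), CH2Cl2, −78 to 0 °C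
Reagents that add atoms: tert-butyldimethylsilyl trifluoromethanesulfonate CC(C)(C)[Si](C)(C)OS(=O)(=O)C(F)(F)F
Why: Soft enolisation by O-silylation of the enone followed by γ-deprotonation at C3 with triethylamine (vinylogous silyl enol ether formation), in which the s-cis enone preferred by the bulky C9 group puts O10 cis to C2 (C9 outside) and the less strained E enol ether forms at C2=C3, while the hindered tertiary C9–H is not removed.

Step 19
Reactants: 31 Diels–Alder precursor
Product: 32 pentacyclic cycloadduct (C1=C2; 3β-OTBS; 10α-OTBS; C19 methyl ester; C7–OTIPS)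
Conditions: PhMe (5 mM), BHT (cat.), 130 °C, sealed tube
Reagents that add atoms: none
Why: Thermal, concerted and suprafacial [4+2] cycloaddition, the known intramolecular Diels–Alder reaction of 1,3,8-nonatrienes to hydrindenes, with the two silyloxy groups raising the diene HOMO and the ester lowering the dienophile LUMO. Ring A closes as the six-membered cycloadduct ring (new bonds C5–C10 and C3–C4) and ring B as the five-membered ring that the C9–C8–C6 tether completes when C5 meets C10. C3 follows from the E enol ether (O3 outside) and C4 from the Z enoate (C19 cis to C6, C18 cis to H5), while C10 and C5 follow from the geometry at C10=C1 (C9 outside, O10 inside) combined with the exo position of the C6 tether, which puts H5 anti to O10 (trans-fused). The step needs this tether-exo, ester-exo transition state and not the ester-endo one that leads to the cis-fused isomer; the conformational preference of the three-atom tether, fused into the rigid bicycle with C9 axial and C6 equatorial on ring C, is what should favour it, since the endo rule does not help here. It also needs one diene face, and only the approach that places C1 anti to C11 and C4 anti to C7 on the forming cyclopentane avoids the C/D bicycle, so the existing centres C6, C8 and C9 select it.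

Step 20
Reactants: 32 pentacyclic cycloadduct
Product: 34 Δ1-3β,7-diol 19,10-lactone (12,13-acetonide), via triol ester 33 (not isolated)
Conditions: TBAF, AcOH (1:1), THF, 0 to 45 °C
Reagents that add atoms: none
Why: Fluoride cleaves the three silyl ethers and the tertiary C10 hydroxyl, held 1,3-diaxial to the C19 ester on the α face, closes the γ-lactone by transesterification, acetic acid buffering the medium against retro-aldol at C3 and migration of the allylic lactone.

Step 21
Reactants: 34 Δ1-3β,7-diol 19,10-lactone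
Product: 35 1β,2β-epoxy-3β,7-diol lactone
Conditions: VO(acac)2 (5 mol%), t-BuOOH, CH2Cl2, 0 °C to rt
Reagents that add atoms: tert-butyl hydroperoxide CC(C)(C)OO
Why: Vanadium-catalysed hydroxyl-directed epoxidation, in which the pseudoaxial 3β-hydroxyl delivers the peroxide oxygen to the β face of C1=C2 (also the face away from the lactone bridge), setting C2–O cis to O3, while the 16-methylene has no free allylic hydroxyl and should not react.

Step 22
Reactants: 35 1β,2β-epoxy-3β,7-diol lactone
Product: 36 2β,3β,7-triol lactone (12,13-acetonide)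
Conditions: Ti(OiPr)4 (1.5 equiv), LiBH4 (2 equiv), THF/PhH, 0 °C to rt
Reagents that add atoms: none
Why: Titanium-assisted hydride opening of a 2,3-epoxy alcohol at the carbon remote from the carbinol: with titanium bridging O3 and the oxirane oxygen, hydride should attack C1 from the α face (the axial path to C2 runs under the lactone bridge), so C2 keeps its β oxygen and the 2β,3β-diol results, the hindered γ-lactone being expected to survive LiBH4 at 0 °C.

Step 23
Reactants: 36 2β,3β,7-triol lactone
Product: 38 2β,3β-dihydroxy-7-oic acid lactone (12,13-acetonide), via C7 aldehyde 37 (not isolated)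
Conditions: TEMPO (20 mol%), PhI(OAc)2 (2.5 equiv), MeCN/H2O (1:1), rt
Reagents that add atoms: water O
Why: Oxoammonium (TEMPO) oxidation with PhI(OAc)2 as terminal oxidant, which takes the unhindered primary C7 alcohol to the aldehyde and, through its hydrate, on to the acid much faster than it oxidises the hindered secondary hydroxyls or cleaves the diol.

Step 24
Reactants: 38 2β,3β-dihydroxy-7-oic acid lactone
Product: 39 CNP0191054.1 (2β,3β,12α,13-tetrahydroxy C19-gibberellin 7-oic acid 19,10-lactone)
Conditions: AcOH/H2O (3:1), 45 °C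
Reagents that add atoms: none
Why: Acid-catalysed acetal hydrolysis under conditions too mild for Wagner–Meerwein rearrangement of the 13-hydroxy-16-ene unit or for opening of the lactone.

**Compound list**

1 | 3-[(tert-butyldimethylsilyl)oxy]propanal | O=CCCO[Si](C)(C)C(C)(C)C | starting material
2 | methyl vinyl ketone | CC(=O)C=C | starting material
3 | (S)-2-{[(tert-butyldimethylsilyl)oxy]methyl}-5-oxohexanal | O=C[C@H](CO[Si](C)(C)C(C)(C)C)CCC(C)=O | intermediate
4 | aldol adduct, (4S)-3-hydroxy-4-{[(tert-butyldimethylsilyl)oxy]methyl}cyclohexanone (carbinol epimers; formed in situ) | O=C1CC(O)[C@H](CO[Si](C)(C)C(C)(C)C)CC1 | intermediate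
5 | (R)-4-{[(tert-butyldimethylsilyl)oxy]methyl}cyclohex-2-en-1-one | O=C1C=C[C@H](CO[Si](C)(C)C(C)(C)C)CC1 | intermediate
6 | 1-(tert-butyldimethylsilyloxy)-1-methoxyethene | C=C(OC)O[Si](C)(C)C(C)(C)C | starting material
7 | methyl 2-[(1S,6R)-3-[(tert-butyldimethylsilyl)oxy]-6-{[(tert-butyldimethylsilyl)oxy]methyl}cyclohex-2-en-1-yl]acetate | CC(C)(C)[Si](C)(C)OC1=C[C@@H](CC(=O)OC)[C@H](CO[Si](C)(C)C(C)(C)C)CC1 | intermediate
8 | methyl 2-[(6R)-6-{[(tert-butyldimethylsilyl)oxy]methyl}-3-oxocyclohex-1-en-1-yl]acetate | O=C1C=C(CC(=O)OC)[C@H](CO[Si](C)(C)C(C)(C)C)CC1 | intermediate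
9 | (2-bromoallyl)trimethylsilane | C=C(Br)C[Si](C)(C)C | starting material
10 | methyl 2-[(1R,2R)-1-(2-bromoprop-2-en-1-yl)-2-{[(tert-butyldimethylsilyl)oxy]methyl}-5-oxocyclohexyl]acetate | O=C1C[C@](CC(Br)=C)(CC(=O)OC)[C@H](CO[Si](C)(C)C(C)(C)C)CC1 | intermediate
11 | hydroxy ester, methyl 2-[(1R,2R)-1-(2-bromoprop-2-en-1-yl)-2-(hydroxymethyl)-5-oxocyclohexyl]acetate (formed in situ) | O=C1C[C@](CC(Br)=C)(CC(=O)OC)[C@H](CO)CC1 | intermediate
12 | cis-fused keto δ-lactone, 4a-(2-bromoallyl)hexahydro-1H-isochromene-3,6-dione (C8 quaternary, H9) | O=C1C[C@]2(CC(Br)=C)CC(=O)OC[C@@H]2CC1 | intermediate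
13 | 12-hydroxy keto lactone (12-OH anti to the C10 arm) | O=C1C[C@]2(CC(Br)=C)CC(=O)OC[C@@H]2C[C@H]1O | intermediate
14 | alkenylchromium(III) dichloride from 13 (formed in situ) | O=C1C[C@]2(CC(=C)[Cr](Cl)Cl)CC(=O)OC[C@@H]2C[C@H]1O | intermediate
15 | tricyclic 12β,13-diol lactone (16-methylene C/D bicycle fused to the δ-lactone) | C=C1C[C@]23C[C@@]1(O)[C@H](O)C[C@H]2COC(=O)C3 | intermediate
16 | 13-hydroxy-12-oxo lactone | C=C1C[C@]23C[C@@]1(O)C(=O)C[C@H]2COC(=O)C3 | intermediate
17 | 12α,13-diol lactone | C=C1C[C@]23C[C@@]1(O)[C@@H](O)C[C@H]2COC(=O)C3 | intermediate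
18 | 12α,13-O-isopropylidene lactone | C=C1C[C@]23C[C@@]1(OC(C)(C)O4)[C@@H]4C[C@H]2COC(=O)C3 | intermediate
19 | (triisopropylsiloxy)methyl chloride | ClCO[Si](C(C)C)(C(C)C)C(C)C | starting material
20 | 6β-[(triisopropylsilyloxy)methyl] lactone | C=C1C[C@]23C[C@@]1(OC(C)(C)O4)[C@@H]4C[C@H]2COC(=O)[C@@H]3CO[Si](C(C)C)(C(C)C)C(C)C | intermediate
21 | lactol (C5 hemiacetal, anomer mixture) | C=C1C[C@]23C[C@@]1(OC(C)(C)O4)[C@@H]4C[C@H]2COC(O)[C@@H]3CO[Si](C(C)C)(C(C)C)C(C)C | intermediate
22 | methyl 2-[bis(2,2,2-trifluoroethoxy)phosphoryl]propanoate | COC(=O)C(C)P(=O)(OCC(F)(F)F)OCC(F)(F)F | starting material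
23 | hydroxy aldehyde, open form of 21 (C9–CH2OH, C6–CHO; formed in situ) | C=C1C[C@@]2(C[C@@]1(OC(C)(C)O3)[C@@H]3C[C@H]2CO)[C@@H](CO[Si](C(C)C)(C(C)C)C(C)C)C=O | intermediate
24 | (Z)-enoate alcohol | C=C1C[C@@]2(C[C@@]1(OC(C)(C)O3)[C@@H]3C[C@H]2CO)[C@@H](CO[Si](C(C)C)(C(C)C)C(C)C)/C=C(/C)C(=O)OC | intermediate
25 | (Z)-enoate C10 aldehyde | C=C1C[C@@]2(C[C@@]1(OC(C)(C)O3)[C@@H]3C[C@H]2C=O)[C@@H](CO[Si](C(C)C)(C(C)C)C(C)C)/C=C(/C)C(=O)OC | intermediate
26 | tert-butyldimethyl(prop-2-yn-1-yloxy)silane | C#CCO[Si](C)(C)C(C)(C)C | starting material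
27 | (E)-alkenylzirconocene chloride from 26 (formed in situ) | Cl[Zr](/C=C/CO[Si](C)(C)C(C)(C)C)(C1C=CC=C1)C1C=CC=C1 | intermediate
28 | (E)-alkenyl(methyl)zinc from 27 (formed in situ) | C[Zn]/C=C/CO[Si](C)(C)C(C)(C)C | intermediate
29 | allylic alcohol (C10 epimer mixture) | C=C1C[C@@]2(C[C@@]1(OC(C)(C)O3)[C@@H]3C[C@H]2C(O)/C=C/CO[Si](C)(C)C(C)(C)C)[C@@H](CO[Si](C(C)C)(C(C)C)C(C)C)/C=C(/C)C(=O)OC | intermediate
30 | (E)-enone | C=C1C[C@@]2(C[C@@]1(OC(C)(C)O3)[C@@H]3C[C@H]2C(=O)/C=C/CO[Si](C)(C)C(C)(C)C)[C@@H](CO[Si](C(C)C)(C(C)C)C(C)C)/C=C(/C)C(=O)OC | intermediate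
31 | Diels–Alder precursor (C9 (1Z,3E)-1,4-bis(silyloxy)dienyl; C6 (Z)-enoate; C7–OTIPS) | C=C1C[C@@]2(C[C@@]1(OC(C)(C)O3)[C@@H]3C[C@H]2/C(O[Si](C)(C)C(C)(C)C)=C/C=C/O[Si](C)(C)C(C)(C)C)[C@@H](CO[Si](C(C)C)(C(C)C)C(C)C)/C=C(/C)C(=O)OC | intermediate
32 | pentacyclic cycloadduct (C1=C2, 3β-OTBS, 10α-OTBS, C19 methyl ester) | C=C1C[C@]23C[C@@]1(OC(C)(C)O4)[C@@H]4C[C@H]2[C@]2(O[Si](C)(C)C(C)(C)C)C=C[C@H](O[Si](C)(C)C(C)(C)C)[C@@](C)(C(=O)OC)[C@H]2[C@@H]3CO[Si](C(C)C)(C(C)C)C(C)C | intermediate
33 | triol ester (3β,7,10α-triol, C19 methyl ester; formed in situ) | C=C1C[C@]23C[C@@]1(OC(C)(C)O4)[C@@H]4C[C@H]2[C@]2(O)C=C[C@H](O)[C@@](C)(C(=O)OC)[C@H]2[C@@H]3CO | intermediate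
34 | Δ1-3β,7-diol 19,10-lactone (12,13-acetonide) | C=C1C[C@]23C[C@@]1(OC(C)(C)O4)[C@@H]4C[C@H]2[C@@]12C=C[C@H](O)[C@@](C)(C(=O)O1)[C@H]2[C@@H]3CO | intermediate
35 | 1β,2β-epoxy-3β,7-diol lactone | C=C1C[C@]23C[C@@]1(OC(C)(C)O4)[C@@H]4C[C@H]2[C@@]12[C@@H]5O[C@@H]5[C@H](O)[C@@](C)(C(=O)O1)[C@H]2[C@@H]3CO | intermediate
36 | 2β,3β,7-triol lactone (12,13-acetonide) | C=C1C[C@]23C[C@@]1(OC(C)(C)O4)[C@@H]4C[C@H]2[C@@]12C[C@H](O)[C@H](O)[C@@](C)(C(=O)O1)[C@H]2[C@@H]3CO | intermediate
37 | C7 aldehyde (formed in situ) | C=C1C[C@]23C[C@@]1(OC(C)(C)O4)[C@@H]4C[C@H]2[C@@]12C[C@H](O)[C@H](O)[C@@](C)(C(=O)O1)[C@H]2[C@@H]3C=O | intermediate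
38 | 2β,3β-dihydroxy-7-oic acid lactone (12,13-acetonide) | C=C1C[C@]23C[C@@]1(OC(C)(C)O4)[C@@H]4C[C@H]2[C@@]12C[C@H](O)[C@H](O)[C@@](C)(C(=O)O1)[C@H]2[C@@H]3C(=O)O | intermediate
39 | CNP0191054.1 | C=C1C[C@]23C[C@@]1(O)[C@@H](O)C[C@H]2[C@@]12C[C@H](O)[C@H](O)[C@@](C)(C(=O)O1)[C@H]2[C@@H]3C(=O)O | target

**Totals.** 24 steps in all; the longest linear sequence is 24 steps (from 1 and 2; every other building block is bought).

**Steps most likely to fail**

1. Step 19 (cycloaddition). The s-cis diene conformer is destabilised by the inside silyloxy group on C10, so ring closure may be slower than thermal decay of the silyl dienol ether; the ester-endo mode may also compete and give the cis-fused hydrindene. Fallback, setting out from aldehyde 25 and returning at 34, builds the two rings stepwise by polar chemistry. A thiazolium-carbene-catalysed intramolecular Stetter reaction joins C10 to C5 and gives the ring B ketone F1. The cerium acetylide of 3,3-diethoxypropyne adds to the open β face of C10 and the alkoxide closes onto the C19 ester to give the alkynyl lactone F2. Lindlar semihydrogenation gives the (Z)-alkene F3, and PPTS in wet acetone frees the (Z)-enal F4. KHMDS forms the lactone enolate at C4, which closes ring A by aldol addition to C3 to give the silyl-protected hydroxy lactone F5. TBAF/AcOH removes the TIPS group and gives 34.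

2. Step 22 (epoxide opening). Hydride may enter at C2 and not at C1, which would give the 1,3-diol, or the lactone may be over-reduced. Fallback, setting out from 34 and returning at 36, avoids the epoxide. Manganese dioxide oxidises the allylic 3-hydroxyl to the enone F6. L-Selectride conjugate reduction and trapping of the C2 enolate with the Davis oxaziridine from the open β face give the 2β-hydroxy 3-ketone F7. K-Selectride then delivers hydride along the equatorial path to give the axial 3β-alcohol, which is 36.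

3. Step 14 (olefination of the lactol). The C10 alkoxide set free on ring opening may add back to the new enoate (oxa-Michael ring closure), and the open hydroxy aldehyde may epimerise at C6 under the basic conditions. Fallback, setting out from lactone 20 and returning at 25, opens the ring before the aldehyde is made. Me3Al-mediated aminolysis with N,O-dimethylhydroxylamine gives the hydroxy Weinreb amide F8, and TESCl/imidazole gives its silyl ether F9. DIBAL-H gives the aldehyde F10, and the same Still–Gennari olefination gives the protected (Z)-enoate F11. Swern oxidation converts the primary TES ether of F11 directly into aldehyde 25.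

**Further compounds**

F1 | step 19 | ring B ketone from the Stetter reaction (C10=O, H5β, C4 epimers) | C=C1C[C@]23C[C@@]1(OC(C)(C)O4)[C@@H]4C[C@H]2C(=O)[C@@H](C(C)C(=O)OC)[C@@H]3CO[Si](C(C)C)(C(C)C)C(C)C
F2 | step 19 | alkynyl 19,10-lactone diethyl acetal (C4 epimers) | C=C1C[C@]23C[C@@]1(OC(C)(C)O4)[C@@H]4C[C@H]2[C@@]5(C#CC(OCC)OCC)OC(=O)C(C)[C@H]5[C@@H]3CO[Si](C(C)C)(C(C)C)C(C)C
F3 | step 19 | (Z)-alkenyl lactone diethyl acetal | C=C1C[C@]23C[C@@]1(OC(C)(C)O4)[C@@H]4C[C@H]2[C@@]5(/C=C\C(OCC)OCC)OC(=O)C(C)[C@H]5[C@@H]3CO[Si](C(C)C)(C(C)C)C(C)C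
F4 | step 19 | (Z)-enal lactone (C3 aldehyde) | C=C1C[C@]23C[C@@]1(OC(C)(C)O4)[C@@H]4C[C@H]2[C@@]5(/C=C\C=O)OC(=O)C(C)[C@H]5[C@@H]3CO[Si](C(C)C)(C(C)C)C(C)C
F5 | step 19 | Δ1-3β-hydroxy 19,10-lactone with C7–OTIPS | C=C1C[C@]23C[C@@]1(OC(C)(C)O4)[C@@H]4C[C@H]2[C@@]12C=C[C@H](O)[C@@](C)(C(=O)O1)[C@H]2[C@@H]3CO[Si](C(C)C)(C(C)C)C(C)C
F6 | step 22 | Δ1-3-oxo lactone (7-hydroxy) | C=C1C[C@]23C[C@@]1(OC(C)(C)O4)[C@@H]4C[C@H]2[C@@]12C=CC(=O)[C@@](C)(C(=O)O1)[C@H]2[C@@H]3CO
F7 | step 22 | 2β-hydroxy-3-oxo lactone (7-hydroxy) | C=C1C[C@]23C[C@@]1(OC(C)(C)O4)[C@@H]4C[C@H]2[C@@]12C[C@H](O)C(=O)[C@@](C)(C(=O)O1)[C@H]2[C@@H]3CO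
F8 | step 14 | hydroxy Weinreb amide | C=C1C[C@@]2(C[C@@]1(OC(C)(C)O3)[C@@H]3C[C@H]2CO)[C@@H](CO[Si](C(C)C)(C(C)C)C(C)C)C(=O)N(C)OC
F9 | step 14 | TES-protected Weinreb amide | C=C1C[C@@]2(C[C@@]1(OC(C)(C)O3)[C@@H]3C[C@H]2CO[Si](CC)(CC)CC)[C@@H](CO[Si](C(C)C)(C(C)C)C(C)C)C(=O)N(C)OC
F10 | step 14 | TES-protected C5 aldehyde | C=C1C[C@@]2(C[C@@]1(OC(C)(C)O3)[C@@H]3C[C@H]2CO[Si](CC)(CC)CC)[C@@H](CO[Si](C(C)C)(C(C)C)C(C)C)C=O
F11 | step 14 | TES-protected (Z)-enoate | C=C1C[C@@]2(C[C@@]1(OC(C)(C)O3)[C@@H]3C[C@H]2CO[Si](CC)(CC)CC)[C@@H](CO[Si](C(C)C)(C(C)C)C(C)C)/C=C(/C)C(=O)OC
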